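The runs were computed with constants of no real substance; scatter was added.

A flat line tempts you to call a flask equilibrated and to reach for removing target, so test that reading before you decide what to do with the beta flask at 3.0 d.

common to all: starting material 1.5 M; free catalyst 1.6 mM
- beta: second substrate 0.75 M; the very flask that is asked about, followed so far
- zeta: second substrate 0.50 M; run made earlier
- flask: second substrate 0.750 M; time 3.0 d

| run | time / h | target / % | starting material / % |
|---|---|---|---|
| beta | 6.00 | 23.6 | 78.0 |
| beta | 10.0 | 22.4 | 75.7 |
| beta | 15.0 | 23.0 | 76.4 |
| beta | 25.0 | 24.3 | 78.4 |
| beta | 40.0 | 21.8 | 77.4 |
| beta | 72.0 | 23.6 | 74.5 |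
| zeta | 0.333 | 17.8 | 83.3 |
| zeta | 0.500 | 21.0 | 78.9 |
| zeta | 0.833 | 27.5 | 72.3 |
| zeta | 1.33 | 31.6 | 68.6 |
| zeta | 2.50 | 35.1 | 65.4 |
| zeta | 4.00 | 35.7 | 64.5 |

(scatter of a reading: 1 percentage point)

- grey: at 3.0 d take out 90% of the target then present, then wait 20 h
- green: at 3.0 d add starting material, 50.0% of the amount charged, then wait 20 h
- blue: change nothing and wait 20 h more
- red: at 3.0 d add free catalyst, 50.0% of the amount charged, then wait 20 h

- removed target is counted in
- the earlier runs were read with a standard deviation of 1 percentage point
- additions bring no volume worth counting

- target, in percent of the starting material first charged, at 3.0 d
- which option adds most target ("none" when 2 percentage points or less is all one gets) (grey / green / blue / red / none)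
- target present, with what was taken out counted in, in percent of the starting material first charged, after blue
- target present, with what was taken out counted in, in percent of the starting material first charged, after red

The beta flask sits at a mean of 23.1% of the starting material charged. The zeta flask, with less second substrate and the same catalyst, ends higher, at 35.4% in its last two readings. An equilibrium with second substrate as a reactant does not move that way, so I count what the catalyst delivers instead.

Target made per catalyst charged, the turnover number, is 217 in beta and 332 in zeta. Multiply each by the equivalents of second substrate per starting material, and you get 108 and 111, which are nearly equal. Their mean, 109, I call the turnover budget: turnovers times equivalents of second substrate. It is read from two runs at one charge of starting material. At that charge of starting material, I take the fraction of target made to be the budget times the catalyst fraction, divided by the equivalents.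

The beta flask reads flat from 6.00 h to 72.0 h, so I expect 23.1% at 3.0 d and the same after blue, and I expect nothing from grey or green, which bring no catalyst. Red brings fresh catalyst, and so new budget. Keeping the equivalents as charged, for want of a reading, its 50.0% of catalyst gives 12 percentage points, well above the margin, and so 34.8% in total. My decision is to charge catalyst.

The forecast gives 23.2% now, 23.2% after blue and 33% after red, and it names red, holding that “the catalyst dies, faster with more second substrate, leaving a fixed turnover budget”. Its figure for red lies below mine.

The flask gives 22.5% at 3.0 d, 22.5% after blue and 34.8% after red, and the best option is red, with 0 points from grey and 0 points from green. After 72.0 h, spent catalyst stands at 100% of the catalyst charged and free catalyst at 0%. Added to the computed 22.5%, the budget's 12 points gives 34.2%, against 34.8%.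

    starting material + free catalyst ⇌ catalyst intermediate A (K = 1.20 /M, k = 12000 /M/h)
    catalyst intermediate A → free catalyst + target (k = 4300 /h)
    second substrate + free catalyst ⇌ catalyst intermediate B (K = 15.0 /M, k = 5800 /M/h)
    catalyst intermediate B → free catalyst + second product (k = 140 /h)
    starting material → decomposition product (k = 1.80 × 10⁻⁴ /h)
    starting material + catalyst intermediate B → spent catalyst (k = 2.20 /M/h)

Now take the neighbour flask with 0.300 equiv of second substrate: the budget gives 38.9% of target. The computed result is 39.2%.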